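The bond to be made joins the alkyne terminus C1 of the butynyl chain to C5' of the bithiophene. Both carbons are brought in as C–H groups of like, nucleophilic polarity and are joined by a palladium-catalysed, silver(I)-mediated dehydrogenative alkynylation, which gives the target directly from two fully esterified halves with no halide or organometallic handle on either. The step exploits the single unsubstituted α-position (C5', adjacent to sulfur) of the 2,2'-bithiophene, its most readily palladated C–H, and the acidic terminal C(sp)–H of the alkyne. The precursors are [2,2'-bithiophen]-5-ylmethyl isovalerate and but-3-ynyl isovalerate, each made by simple acylation.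

Key step: step 4

Remark: the target has no stereocentre and no stereogenic double bond, so it is a single achiral compound and no stereocontrol is needed.

Step 1
Reactants: 1 2,2'-bithiophene-5-carbaldehyde
Product: 2 [2,2'-bithiophen]-5-ylmethanol
Conditions: NaBH4 (0.6 equiv), THF/MeOH, 0 °C; then H2O (neutral quench)
Reagents that add atoms: none
Why: Chemoselective NaBH4 hydride reduction of the aryl aldehyde to the primary alcohol; the thiophene rings are inert and the neutral aqueous quench avoids ionisation of the thenylic alcohol.

Step 2
Reactants: 2 [2,2'-bithiophen]-5-ylmethanol; 3 3-methylbutanoyl chloride (isovaleryl chloride)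
Product: 4 [2,2'-bithiophen]-5-ylmethyl 3-methylbutanoate
Conditions: 3 (1.2 equiv), Et3N (1.5 equiv), DMAP (cat.), CH2Cl2, 0 °C to rt; chromatography on Et3N-deactivated silica
Reagents that add atoms: 3-methylbutanoyl chloride (3), CC(C)CC(=O)Cl
Why: DMAP-catalysed acylation of a primary alcohol with an acid chloride (nucleophilic acyl substitution) under amine-buffered conditions, which should keep the acid-sensitive thenylic C–O bond intact.

Step 3
Reactants: 5 but-3-yn-1-ol; 3 3-methylbutanoyl chloride (isovaleryl chloride)
Product: 6 but-3-yn-1-yl 3-methylbutanoate
Conditions: 3 (1.1 equiv), Et3N (1.5 equiv), DMAP (cat.), CH2Cl2, 0 °C to rt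
Reagents that add atoms: 3-methylbutanoyl chloride (3), CC(C)CC(=O)Cl
Why: DMAP-catalysed acylation of the unhindered primary homopropargylic alcohol with an acid chloride (nucleophilic acyl substitution); the terminal alkyne is inert to these conditions.

Step 4
Reactants: 4 [2,2'-bithiophen]-5-ylmethyl 3-methylbutanoate; 6 but-3-yn-1-yl 3-methylbutanoate
Product: 8 [5'-(4-(3-methylbutanoyloxy)but-1-yn-1-yl)-[2,2'-bithiophen]-5-yl]methyl 3-methylbutanoate, via silver acetylide 7 (not isolated)
Conditions: Pd2(dba)3 (1 mol %), Ag2O (1.5 equiv), PivOH (30 mol %), DME, 80 °C, Ar, dark; 6 (2 equiv) added slowly by syringe pump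
Reagents that add atoms: none
Why: Pd(II) pivalate should palladate the C5'–H of 4 by carboxylate-assisted concerted metalation–deprotonation, while Ag2O converts the terminal alkyne 6 into silver acetylide 7; transmetalation gives a thienyl(alkynyl)palladium(II) species, reductive elimination forms the C(sp)–C(sp2) bond, and Ag(I) reoxidises Pd(0), depositing silver metal. The closest known reaction type is the palladium-catalysed oxidative C–H/C–H cross-coupling of thiophenes with terminal alkynes (a dehydrogenative Sonogashira-type heteroarene alkynylation). No ring is closed and no stereocentre is formed. Site selectivity is secured by the substrate, since C5' is the only free α-position of the bithiophene and the β C–H bonds are far less reactive towards this palladation. Cross-coupling must also outrun Glaser-type alkyne dimerisation and oxidative thiophene dimerisation, which the low palladium loading, the slow addition and the excess of the cheap alkyne are meant to ensure. Both isovalerate esters should survive the neutral, alkoxide-free medium.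

Compound list
1 | 2,2'-bithiophene-5-carbaldehyde | O=Cc1ccc(-c2cccs2)s1 | starting material
2 | [2,2'-bithiophen]-5-ylmethanol | OCc1ccc(-c2cccs2)s1 | intermediate
3 | 3-methylbutanoyl chloride (isovaleryl chloride) | CC(C)CC(=O)Cl | starting material
4 | [2,2'-bithiophen]-5-ylmethyl 3-methylbutanoate | CC(C)CC(=O)OCc1ccc(-c2cccs2)s1 | intermediate
5 | but-3-yn-1-ol | C#CCCO | starting material
6 | but-3-yn-1-yl 3-methylbutanoate | CC(C)CC(=O)OCCC#C | intermediate
7 | silver(I) acetylide of 6 (silver 4-(3-methylbutanoyloxy)but-1-yn-1-ide) | CC(C)CC(=O)OCCC#C[Ag] | intermediate
8 | [5'-(4-(3-methylbutanoyloxy)but-1-yn-1-yl)-[2,2'-bithiophen]-5-yl]methyl 3-methylbutanoate (CNP0154475.0) | CC(C)CC(=O)OCCC#Cc1ccc(-c2ccc(COC(=O)CC(C)C)s2)s1 | target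

Total step count: 4. Longest linear sequence: 3 steps (1 → 2 → 4 → 8); the alkyne ester 6 is made in one parallel step.

Steps most likely to fail

Step 4 (key step). Oxidative homocoupling of the alkyne or of the thiophene may outpace the cross-coupling, or palladation of the electron-rich bithiophene may be sluggish. The fallback sets out from compound 4 and replaces the C–H/C–H union by a halide-based cross-coupling. Electrophilic bromination of the free α-position with NBS (1.0 equiv, DMF, 0 °C, dark) should give (5'-bromo-[2,2'-bithiophen]-5-yl)methyl 3-methylbutanoate F1. A Sonogashira coupling of F1 with compound 6 (Pd(PPh3)2Cl2, CuI, Et3N, THF, rt to 50 °C) then comes back to the route at compound 8.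

Step 2. The electron-rich thenylic C–O bond may ionise during acylation or on silica, leading to chloride substitution or Friedel–Crafts-type self-alkylation at the free α-position. The fallback sets out from compound 2 and reverses the roles of the partners in a Mitsunobu esterification with 3-methylbutanoic acid (PPh3, DIAD, THF, 0 °C). The alcohol carbon is then the electrophile and the carboxylate the nucleophile under neutral conditions. It comes back to the route at compound 4 and makes no new compound (entry F0).

Step 1. The reduction itself is routine; the risk is acid-promoted etherification or oligomerisation of the sensitive bithienylmethanol during work-up, purification or storage. The fallback sets out from compound 3 and bypasses alcohol 2 altogether by building the thiophene–thiophene bond after the ester is in place. Acylation of commercial (5-bromothiophen-2-yl)methanol with 3 (Et3N, DMAP, CH2Cl2, 0 °C) should give (5-bromothiophen-2-yl)methyl 3-methylbutanoate F2. A Stille coupling of F2 with commercial 2-(tributylstannyl)thiophene (Pd(PPh3)4, toluene, 100 °C, neutral conditions that spare the ester) comes back to the route at compound 4.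

Further compounds
F1 | step 4 | (5'-bromo-[2,2'-bithiophen]-5-yl)methyl 3-methylbutanoate | CC(C)CC(=O)OCc1ccc(-c2ccc(Br)s2)s1
F0 | step 2 | none | none
F2 | step 1 | (5-bromothiophen-2-yl)methyl 3-methylbutanoate | CC(C)CC(=O)OCc1ccc(Br)s1
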